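Ring A is disconnected across three bonds, C4a–C8a, C5–C6 and C8–C8a, into a four-carbon cyclobutenone and a two-carbon ynol ether. The benzannulation exploits the oxygen pattern of ring A: oxygen on C5, C7, C8 and C8a, hydrogen only on C6, and the C8a oxygen meta to the C5 methoxy across C4a, the resorcinol monoether pattern this reaction delivers. One thermal operation builds the pentasubstituted ring A with the C8a hydroxyl free, O8 benzylated and the aryl-bearing C4 already on C4a. The precursors are 4-(benzyloxy)-3-methoxycyclobutenone and a silyl-protected 1-aryl-3-methoxypropargyl alcohol. A lactonising Wittig reaction then closes ring B, and hydrogenolysis frees the C8 hydroxyl.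

Key step: step 5

Remark on the chemistry: the target is achiral. The stereocentres of 6, 9, 10, 12, 14, 15 and 16 are formed racemic (12 as a mixture of diastereomers) and all are removed before the end, so no stereocontrol is needed.

Step 1
Reactants: 1 chloroacetaldehyde dimethyl acetal (2-chloro-1,1-dimethoxyethane)
Product: 3 methoxyacetylene (methoxyethyne), via sodium methoxyacetylide 2 (not isolated)
Conditions: NaNH2 (3 equiv), liq. NH3, −33 °C; then cold aq. NaCl, distil into Et2O at −78 °C
Reagents that add atoms: none
Why: Sodium amide effects two successive β-eliminations (methanol, then HCl) from the chloroacetal and deprotonates the resulting ynol ether, the standard alkoxyacetylene synthesis by double elimination, and hydrolysis of acetylide 2 releases the volatile alkyne, which is kept as a cold solution.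

Step 2
Reactants: 4 benzyloxyacetyl chloride; 3 methoxyacetylene
Product: 6 4-(benzyloxy)-3-methoxycyclobut-2-en-1-one (racemic), via benzyloxyketene 5 (not isolated)
Conditions: Et3N, Et2O, 0 °C, 4 added slowly to excess 3
Reagents that add atoms: none
Why: Dehydrochlorination of 4 by Et3N gives benzyloxyketene 5, which is trapped in a ketene–ynol ether [2+2] cycloaddition in which the ketene carbonyl carbon bonds to the unsubstituted, nucleophilic alkyne carbon, so that the methoxy group lands on C3 next to the benzyloxy-bearing C4; the C4 stereocentre forms racemic and is lost in step 5.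

Step 3
Reactants: 1 chloroacetaldehyde dimethyl acetal; 7 3,4-dimethoxybenzaldehyde
Product: 9 1-(3,4-dimethoxyphenyl)-3-methoxyprop-2-yn-1-ol (racemic), via lithium methoxyacetylide 8 (not isolated)
Conditions: LiNEt2 (3 equiv), THF, 0 °C; then 7, −78 → 0 °C; H2O
Reagents that add atoms: none
Why: LiNEt2 converts the chloroacetal by double elimination and deprotonation into lithium methoxyacetylide 8 without isolation of the volatile alkyne, and 1,2-addition of this acetylide to the non-enolisable aldehyde gives the propargylic alcohol, whose carbinol stereocentre forms racemic and is removed by the oxidation in step 7.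

Step 4
Reactants: 9 1-(3,4-dimethoxyphenyl)-3-methoxyprop-2-yn-1-ol
Product: 10 tert-butyl{[1-(3,4-dimethoxyphenyl)-3-methoxyprop-2-yn-1-yl]oxy}dimethylsilane (racemic)
Conditions: TBSCl, imidazole, DMF, rt
Reagents that add atoms: tert-butyldimethylsilyl chloride, CC(C)(C)[Si](C)(C)Cl
Why: Silylation of a secondary alcohol with TBSCl and imidazole under basic conditions masks the hydroxyl, which would otherwise be acylated by the ketene in step 5, and spares the acid-sensitive ynol ether.

Step 5
Reactants: 6 4-(benzyloxy)-3-methoxycyclobut-2-en-1-one; 10 tert-butyl{[1-(3,4-dimethoxyphenyl)-3-methoxyprop-2-yn-1-yl]oxy}dimethylsilane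
Product: 15 6-(benzyloxy)-2-[(tert-butyldimethylsilyloxy)(3,4-dimethoxyphenyl)methyl]-3,5-dimethoxyphenol (racemic), via vinylketene 11 (not isolated), via 4-vinylcyclobutenone 12 (not isolated), via dienylketene 13 (not isolated), via cyclohexadienone 14 (not isolated)
Conditions: toluene, 80 °C then 110 °C, Ar; 6 (1.3 equiv) added slowly to 10
Reagents that add atoms: none
Why: Proposed new method: heating opens 6 by conrotatory 4π cleavage of its C1–C4 bond, the benzyloxy donor rotating outward, to vinylketene 11, whose carbonyl carbon (future C8a) is attacked by the oxygen-remote carbon of ynol ether 10 (future C4a) while its α-carbon (C6) bonds to the methoxy-bearing alkyne carbon (C5), a [2+2] cycloaddition that gives 4-vinylcyclobutenone 12. Reversible 4π opening of 12 gives dienylketene 13, and ring A closes by thermally allowed disrotatory 6π electrocyclisation between the ketene carbon and the benzyloxy-bearing terminus (the C8–C8a bond) to cyclohexadienone 14, which enolises to phenol 15 because C8 still carries one hydrogen. The closest known reaction is the Danheiser benzannulation of 3-alkyl- and 3-arylcyclobutenones with alkoxy- and siloxyalkynes; what has not been shown is a cyclobutenone oxygenated at both C3 and C4, and the easy thermal opening of squarate-derived 4-alkoxycyclobutenones argues that the C4 donor lowers the barrier of the first step. No stereocentre is created: ring A is planar and the silyloxy-bearing carbon is carried through unchanged as a racemate. The only selectivity needed is the orientation of the [2+2] step, which the polarisation of the ynol ether secures by making the carbinol-bearing carbon the nucleophile toward the ketene carbonyl; slow addition of 6 keeps the concentration of 11 low and so suppresses its dimerisation.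

Step 6
Reactants: 15 6-(benzyloxy)-2-[(tert-butyldimethylsilyloxy)(3,4-dimethoxyphenyl)methyl]-3,5-dimethoxyphenol
Product: 16 6-(benzyloxy)-2-[(3,4-dimethoxyphenyl)(hydroxy)methyl]-3,5-dimethoxyphenol (racemic)
Conditions: Bu4NF, THF, 0 °C; then H2O
Reagents that add atoms: none
Why: Fluoride-induced cleavage of the silyl ether under basic conditions frees the carbinol without the acid that would ionise this electron-rich o-hydroxybenzhydryl system.

Step 7
Reactants: 16 6-(benzyloxy)-2-[(3,4-dimethoxyphenyl)(hydroxy)methyl]-3,5-dimethoxyphenol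
Product: 17 [3-(benzyloxy)-2-hydroxy-4,6-dimethoxyphenyl](3,4-dimethoxyphenyl)methanone
Conditions: activated MnO2 (excess), CH2Cl2, rt
Reagents that add atoms: none
Why: Activated MnO2 oxidises doubly benzylic alcohols chemoselectively under neutral heterogeneous conditions, and the resulting ketone is stabilised by the hydrogen bond to the C8a hydroxyl; the racemic stereocentre disappears here.

Step 8
Reactants: 17 [3-(benzyloxy)-2-hydroxy-4,6-dimethoxyphenyl](3,4-dimethoxyphenyl)methanone
Product: 19 8-(benzyloxy)-4-(3,4-dimethoxyphenyl)-5,7-dimethoxy-2H-chromen-2-one, via acyl ylide 18 (not isolated)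
Conditions: Ph3P=C=C=O, toluene, 110 °C
Reagents that add atoms: (triphenylphosphoranylidene)ketene, O=C=C=P(c1ccccc1)(c1ccccc1)c1ccccc1
Why: The phenol adds across the C=C bond of the cumulated ylide to give the ester-stabilised ylide 18, and intramolecular Wittig olefination of the neighbouring diaryl ketone forms C3=C4 and closes the lactone ring B.

Step 9
Reactants: 19 8-(benzyloxy)-4-(3,4-dimethoxyphenyl)-5,7-dimethoxy-2H-chromen-2-one
Product: 20 8-hydroxy-4-(3,4-dimethoxyphenyl)-5,7-dimethoxy-2H-chromen-2-one (8-hydroxy-5,7,3',4'-tetramethoxy-4-phenylcoumarin)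
Conditions: H2 (1 atm), Pd/C, EtOAc, rt
Reagents that add atoms: none
Why: Catalytic hydrogenolysis cleaves the benzyl aryl ether at room temperature, while the conjugated, aryl-substituted C3=C4 bond of the coumarin is hydrogenated far more slowly under these conditions.

Compound list

1 | chloroacetaldehyde dimethyl acetal (2-chloro-1,1-dimethoxyethane) | COC(CCl)OC | starting material
2 | sodium methoxyacetylide | COC#[C-].[Na+] | intermediate (not isolated)
3 | methoxyacetylene (methoxyethyne) | COC#C | intermediate
4 | benzyloxyacetyl chloride | O=C(Cl)COCc1ccccc1 | starting material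
5 | benzyloxyketene | O=C=COCc1ccccc1 | intermediate (not isolated)
6 | 4-(benzyloxy)-3-methoxycyclobut-2-en-1-one, racemic | O=C1C=C(OC)C1OCc1ccccc1 | intermediate
7 | 3,4-dimethoxybenzaldehyde | COc1ccc(C=O)cc1OC | starting material
8 | lithium methoxyacetylide | COC#[C-].[Li+] | intermediate (not isolated)
9 | 1-(3,4-dimethoxyphenyl)-3-methoxyprop-2-yn-1-ol, racemic | COC#CC(O)c1ccc(OC)c(OC)c1 | intermediate
10 | tert-butyl{[1-(3,4-dimethoxyphenyl)-3-methoxyprop-2-yn-1-yl]oxy}dimethylsilane, racemic | COC#CC(O[Si](C)(C)C(C)(C)C)c1ccc(OC)c(OC)c1 | intermediate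
11 | (3Z)-4-(benzyloxy)-3-methoxybuta-1,3-dien-1-one (vinylketene, benzyloxy trans to C2) | O=C=C/C(OC)=C/OCc1ccccc1 | intermediate (not isolated)
12 | 4-[(Z)-2-(benzyloxy)-1-methoxyethenyl]-2-[(tert-butyldimethylsilyloxy)(3,4-dimethoxyphenyl)methyl]-3-methoxycyclobut-2-en-1-one, racemic mixture of diastereomers | O=C1C(C(O[Si](C)(C)C(C)(C)C)c2ccc(OC)c(OC)c2)=C(OC)C1/C(OC)=C/OCc1ccccc1 | intermediate (not isolated)
13 | (3E,5Z)-6-(benzyloxy)-2-[(tert-butyldimethylsilyloxy)(3,4-dimethoxyphenyl)methyl]-3,5-dimethoxyhexa-1,3,5-trien-1-one (dienylketene, C2 and C5 cis across C3=C4), racemic | O=C=C(C(O[Si](C)(C)C(C)(C)C)c1ccc(OC)c(OC)c1)/C(OC)=C\C(OC)=C\OCc1ccccc1 | intermediate (not isolated)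
14 | 6-(benzyloxy)-2-[(tert-butyldimethylsilyloxy)(3,4-dimethoxyphenyl)methyl]-3,5-dimethoxycyclohexa-2,4-dien-1-one, racemic mixture of diastereomers | O=C1C(C(O[Si](C)(C)C(C)(C)C)c2ccc(OC)c(OC)c2)=C(OC)C=C(OC)C1OCc1ccccc1 | intermediate (not isolated)
15 | 6-(benzyloxy)-2-[(tert-butyldimethylsilyloxy)(3,4-dimethoxyphenyl)methyl]-3,5-dimethoxyphenol, racemic | COc1ccc(C(O[Si](C)(C)C(C)(C)C)c2c(O)c(OCc3ccccc3)c(OC)cc2OC)cc1OC | intermediate
16 | 6-(benzyloxy)-2-[(3,4-dimethoxyphenyl)(hydroxy)methyl]-3,5-dimethoxyphenol, racemic | COc1ccc(C(O)c2c(O)c(OCc3ccccc3)c(OC)cc2OC)cc1OC | intermediate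
17 | [3-(benzyloxy)-2-hydroxy-4,6-dimethoxyphenyl](3,4-dimethoxyphenyl)methanone | COc1ccc(C(=O)c2c(O)c(OCc3ccccc3)c(OC)cc2OC)cc1OC | intermediate
18 | 6-(benzyloxy)-2-(3,4-dimethoxybenzoyl)-3,5-dimethoxyphenyl (triphenylphosphoranylidene)acetate | COc1ccc(C(=O)c2c(OC(=O)C=P(c3ccccc3)(c3ccccc3)c3ccccc3)c(OCc3ccccc3)c(OC)cc2OC)cc1OC | intermediate (not isolated)
19 | 8-(benzyloxy)-4-(3,4-dimethoxyphenyl)-5,7-dimethoxy-2H-chromen-2-one | COc1ccc(-c2cc(=O)oc3c(OCc4ccccc4)c(OC)cc(OC)c23)cc1OC | intermediate
20 | 8-hydroxy-4-(3,4-dimethoxyphenyl)-5,7-dimethoxy-2H-chromen-2-one (8-hydroxy-5,7,3',4'-tetramethoxy-4-phenylcoumarin) | COc1ccc(-c2cc(=O)oc3c(O)c(OC)cc(OC)c23)cc1OC | target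

Total step count: 9 steps.
Longest linear sequence: 7 steps (steps 3, 4, 5, 6, 7, 8, 9 from 3,4-dimethoxybenzaldehyde 7; equally steps 1, 2, 5, 6, 7, 8, 9 from acetal 1).

The three steps most likely to fail

Step 5 (the key step, proposed new method). The electron-rich vinylketene may dimerise or acylate the product phenol faster than it is captured by the hindered ynol ether. The second ring opening may also stall at the 4-vinylcyclobutenone, or the silyloxy group ortho to the new phenol may be lost thermally through an o-quinone methide. The fallback uses only known chemistry, sets out from 3,4-dimethoxybenzaldehyde 7 and comes back to the route at the target 20; since it needs neither 6 nor 10, it also stands behind steps 1 to 4.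
- Aldol addition of the lithium enolate of ethyl acetate (LiN(iPr)2, THF, −78 °C) to 7 should give ethyl 3-(3,4-dimethoxyphenyl)-3-hydroxypropanoate F1.
- MnO2 oxidation of this benzylic alcohol should give the β-keto ester ethyl 3-(3,4-dimethoxyphenyl)-3-oxopropanoate F2.
- Separately, Dakin oxidation (H2O2, NaOH) of commercial 2-hydroxy-4,6-dimethoxybenzaldehyde (COc1cc(O)c(C=O)c(OC)c1) should give 3,5-dimethoxybenzene-1,2-diol F3.
- Pechmann condensation of F2 with F3 (CF3CO2H, 70 °C) can close the pyranone only through the hydroxyl that has a free ortho carbon, the one not flanked by a methoxy group. It should therefore give 20 directly, with the other hydroxyl becoming the C8 hydroxyl.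

Step 7. The free, highly electron-rich phenol ring may be oxidised toward a quinone alongside the carbinol, and the o-hydroxybenzhydrol 16 may ionise to an o-quinone methide and oligomerise during handling. The fallback masks the phenol before the carbinol is unveiled; it sets out from 15 and comes back at 17.
- Alkylation of 15 with chloromethyl methyl ether (iPr2NEt, CH2Cl2) should give the methoxymethyl ether tert-butyl{[3-(benzyloxy)-4,6-dimethoxy-2-(methoxymethoxy)phenyl](3,4-dimethoxyphenyl)methoxy}dimethylsilane F4.
- Desilylation with Bu4NF should give the carbinol [3-(benzyloxy)-4,6-dimethoxy-2-(methoxymethoxy)phenyl](3,4-dimethoxyphenyl)methanol F5.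
- Oxidation with Dess–Martin periodinane (NaHCO3, CH2Cl2), now without a free phenol, should give the ketone [3-(benzyloxy)-4,6-dimethoxy-2-(methoxymethoxy)phenyl](3,4-dimethoxyphenyl)methanone F6.
- Brief treatment with HCl in methanol should remove the acetal ortho to the carbonyl and give 17.

Step 8. Addition of the doubly flanked, hydrogen-bonded phenol to the cumulated ylide may be slow, and the ester-stabilised ylide 18 may fail to olefinate the hindered, electron-rich diaryl ketone and simply accumulate. The fallback replaces the phosphorane by a more nucleophilic phosphonate carbanion; it sets out from 17 and comes back at 19.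
- Esterification of 17 with diethylphosphonoacetic acid (carbodiimide EDC, DMAP, CH2Cl2) should give 6-(benzyloxy)-2-(3,4-dimethoxybenzoyl)-3,5-dimethoxyphenyl (diethoxyphosphoryl)acetate F7.
- Intramolecular Horner–Wadsworth–Emmons olefination (LiCl, DBU, MeCN) should then close ring B to 19.

Further compounds

F1 | step 5 | ethyl 3-(3,4-dimethoxyphenyl)-3-hydroxypropanoate, racemic | CCOC(=O)CC(O)c1ccc(OC)c(OC)c1
F2 | step 5 | ethyl 3-(3,4-dimethoxyphenyl)-3-oxopropanoate | CCOC(=O)CC(=O)c1ccc(OC)c(OC)c1
F3 | step 5 | 3,5-dimethoxybenzene-1,2-diol | COc1cc(O)c(O)c(OC)c1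
F4 | step 7 | tert-butyl{[3-(benzyloxy)-4,6-dimethoxy-2-(methoxymethoxy)phenyl](3,4-dimethoxyphenyl)methoxy}dimethylsilane, racemic | COCOc1c(OCc2ccccc2)c(OC)cc(OC)c1C(O[Si](C)(C)C(C)(C)C)c1ccc(OC)c(OC)c1
F5 | step 7 | [3-(benzyloxy)-4,6-dimethoxy-2-(methoxymethoxy)phenyl](3,4-dimethoxyphenyl)methanol, racemic | COCOc1c(OCc2ccccc2)c(OC)cc(OC)c1C(O)c1ccc(OC)c(OC)c1
F6 | step 7 | [3-(benzyloxy)-4,6-dimethoxy-2-(methoxymethoxy)phenyl](3,4-dimethoxyphenyl)methanone | COCOc1c(OCc2ccccc2)c(OC)cc(OC)c1C(=O)c1ccc(OC)c(OC)c1
F7 | step 8 | 6-(benzyloxy)-2-(3,4-dimethoxybenzoyl)-3,5-dimethoxyphenyl (diethoxyphosphoryl)acetate | CCOP(=O)(OCC)CC(=O)Oc1c(OCc2ccccc2)c(OC)cc(OC)c1C(=O)c1ccc(OC)c(OC)c1
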